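**Plan**

1. Locants: ring A is C1 (quaternary, bears C15H2OAc)–C2H2–C3H(OH)–C4H(OAc)–C5Me2–C6 (quaternary). The cage is C6–C7H2–C8H, the cyclopropane C8–C9–C10 (C9 on C1, C10 bears CH3) and C10–C11H(OAc)–C6.
2. Retrosynthesis: the acetates and the C3 carbinol go back to a tetracyclic α-ketol. C1–C6 and C3–C4 are cut together (Michael addition, then carbene-catalysed crossed benzoin) to a bicyclo[3.1.0]hexan-2-one with an endo (E)-enal arm on C9 and a CMe2CHO arm on C6. Then C5–C6 (ketal Claisen), C1–C15 (cuprate on an alkynoate) and the cyclopropane (tethered carbene) lead to 2-methylcyclopent-2-enone.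
3. Forward: the cyclopentane C10–C11–C6–C7–C8 is bought, the cyclopropane is added by intramolecular cyclopropanation, the two arms are attached, and one operation closes the remaining five-membered rings of the nortricyclene and ring A.
4. Enabling feature: the all-cis cyclopropane holds C1 face to face with C6. O=C11 and O=C3 are 1,5-related, so C1–C6 forms with natural polarity; the 1,2-dioxygenated pair C3/C4 is joined with reversed polarity.
5. Stereochemistry: a CBS reduction sets the C11 carbinol, which steers the carbene to one alkene face (C8, C9, C10) and is then oxidised. The cyclopropane relays to C6 and C1 in the key step. C4 is thermodynamic, C3 comes from equatorial hydride attack, and C11 from a transannular hydride shift from C3–H.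

Key step: step 14

Remark: in bicyclo[3.1.0]hexane names, positions 1 to 6 are C10, C11, C6, C7, C8, C9; the C6 configuration of 12–23 (drawn as the expected epimer, substituent anti to the cyclopropane) is planarised in step 14, so both epimers converge.

**Route**

Step 1
Reactants: 1 2-methylcyclopent-2-en-1-one
Product: 2 (R)-2-methylcyclopent-2-en-1-ol
Conditions: (S)-2-methyl-CBS-oxazaborolidine (10 mol%), BH3·SMe2 (0.6 equiv), THF, −20 °C
Reagents that add atoms: none
Why: Corey–Bakshi–Shibata reduction, with the alkenyl arm of the enone as the large group, should give the (R)-carbinol (C11), the only stereocentre set by a catalyst.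

Step 2
Reactants: 2 (R)-2-methylcyclopent-2-en-1-ol
Product: 4 (R)-2-methylcyclopent-2-en-1-yl diazoacetate, via bromoacetate 3 (not isolated)
Conditions: BrCH2COBr, NaHCO3, MeCN, 0 °C; then TsNHNHTs, DBU, THF, 0 °C
Reagents that add atoms: bromoacetyl bromide BrCC(Br)=O; N,N'-ditosylhydrazine Cc1ccc(cc1)S(=O)(=O)NNS(=O)(=O)c1ccc(C)cc1
Why: O-acylation, then displacement of bromide by the ditosylhydrazine anion and two sulfinate eliminations (a standard diazoacetate synthesis), leaves the carbinol centre untouched.

Step 3
Reactants: 4 (R)-2-methylcyclopent-2-en-1-yl diazoacetate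
Product: 5 tricyclic cyclopropane lactone (C11 oxygen lactonised onto the C1 carbonyl carried endo by C9; CH3 on C10)
Conditions: dirhodium tetrakis(caprolactamate) Rh2(cap)4 (1 mol%), CH2Cl2, 40 °C, slow addition of 4
Reagents that add atoms: none
Why: intramolecular cyclopropanation of an allylic diazoacetate through a rhodium carbenoid; the five-membered lactone tether allows addition only to the alkene face cis to the ester oxygen, so the C11 carbinol sets C8, C9 and C10 and places C1 endo on C9.

Step 4
Reactants: 5 tricyclic cyclopropane lactone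
Product: 6 lactol of 5 (anomers)
Conditions: i-Bu2AlH (1.1 equiv), CH2Cl2, −78 °C
Reagents that add atoms: none
Why: partial reduction of a γ-lactone stops at the aluminium hemiacetal at low temperature.

Step 5
Reactants: 6 lactol of 5
Product: 7 6-endo-ethynyl-1-methylbicyclo[3.1.0]hexan-2-ol (hydroxyl cis to the cyclopropane)
Conditions: dimethyl (1-diazo-2-oxopropyl)phosphonate, K2CO3, MeOH, 0 → 23 °C
Reagents that add atoms: dimethyl (1-diazo-2-oxopropyl)phosphonate COP(=O)(OC)C(=[N+]=[N-])C(C)=O
Why: Ohira–Bestmann (Seyferth–Gilbert) homologation of the open hydroxy-aldehyde form of the lactol should give the alkyne (C1≡C2) with the cis-cyclopropane intact and free the C11 hydroxyl.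

Step 6
Reactants: 7 6-endo-ethynyl-1-methylbicyclo[3.1.0]hexan-2-ol
Product: 8 6-endo-ethynyl-1-methylbicyclo[3.1.0]hexan-2-one
Conditions: Dess–Martin periodinane, NaHCO3, CH2Cl2, 23 °C
Reagents that add atoms: none
Why: Dess–Martin oxidation; the directing carbinol has done its work and becomes the ketone needed for enolate chemistry at C6.

Step 7
Reactants: 8 6-endo-ethynyl-1-methylbicyclo[3.1.0]hexan-2-one; 9 3-methylbut-2-en-1-ol (prenol)
Product: 12 6-endo-ethynyl-1-methyl-3-(2-methylbut-3-en-2-yl)bicyclo[3.1.0]hexan-2-one, via dimethyl ketal 10 (not isolated), via prenyl enol ether 11 (not isolated)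
Conditions: HC(OMe)3, TsOH·H2O (5 mol%), MeOH, 23 °C; evaporate; 9 (3 equiv), 2,4-dinitrophenol (5 mol%), xylenes, 140 °C (−MeOH)
Reagents that add atoms: none
Why: ketal Claisen rearrangement: acetal exchange and loss of methanol give the prenyl enol ether (C6 is the only enolisable position), whose [3,3]-shift makes the C6–C5 bond to the gem-dimethyl carbon and leaves a vinyl group as the masked C4 aldehyde.

Step 8
Reactants: 12 6-endo-ethynyl-1-methyl-3-(2-methylbut-3-en-2-yl)bicyclo[3.1.0]hexan-2-one
Product: 13 methyl alkynoate (CO2Me on the alkyne terminus of 12)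
Conditions: PdCl2 (5 mol%), CuCl2 (2.2 equiv), NaOAc (2.2 equiv), CO (1 atm), MeOH, 23 °C
Reagents that add atoms: carbon monoxide [C-]#[O+]; methanol CO
Why: palladium-catalysed oxidative alkoxycarbonylation of a terminal alkyne adds C3 without the strong base that acetylide acylation would need beside the ketone.

Step 9
Reactants: 14 4-methoxybenzyl alcohol; 15 tributyl(iodomethyl)stannane
Product: 16 tributyl[(4-methoxybenzyloxy)methyl]stannane
Conditions: NaH, THF–DMF, 0 → 23 °C
Reagents that add atoms: none
Why: Williamson ether synthesis on a reactive α-stannyl iodide.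

Step 10
Reactants: 13 methyl alkynoate; 16 tributyl[(4-methoxybenzyloxy)methyl]stannane
Product: 19 methyl (E)-enoate (C15H2OPMB on C1; ester cis to the cyclopropane carbon C9), via alkoxymethyllithium 17 (not isolated), via lithium cuprate 18 (not isolated)
Conditions: 16 (2.4 equiv), n-BuLi (2.3 equiv), THF, −78 °C; CuBr·SMe2 (1.15 equiv), −78 → −50 °C; 13, −78 °C; MeOH then aq. NH4Cl, −78 °C
Reagents that add atoms: none
Why: tin–lithium exchange, cuprate formation and syn-carbocupration (conjugate addition) of the alkynoate; cold protonation of the alkenylcopper with retention puts CH2OPMB cis to H, so the ester is cis to C9.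

Step 11
Reactants: 19 methyl (E)-enoate
Product: 20 (E)-allylic alcohol with C11 carbinol (C11 epimers)
Conditions: i-Bu2AlH (5 equiv), CH2Cl2, −78 → 0 °C
Reagents that add atoms: none
Why: hydride reduction of the enoate (1,2) and of the ketone; the C11 configuration is irrelevant because step 12 removes it.

Step 12
Reactants: 20 (E)-allylic alcohol with C11 carbinol
Product: 21 (E)-keto-enal (C3 aldehyde; C11 ketone; vinyl on C5)
Conditions: Dess–Martin periodinane (3 equiv), NaHCO3, CH2Cl2, 0 → 23 °C
Reagents that add atoms: none
Why: Dess–Martin oxidation of both alcohols under buffered conditions should keep the alkene geometry.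

Step 13
Reactants: 21 (E)-keto-enal
Product: 23 keto-enal-aldehyde (C3 and C4 aldehydes; C11 ketone), via vicinal diol 22 (not isolated)
Conditions: OsO4 (2 mol%), NaIO4 (4 equiv), 2,6-lutidine (2 equiv), 1,4-dioxane–H2O (3:1), 23 °C
Reagents that add atoms: osmium tetroxide O=[Os](=O)(=O)=O (catalytic oxygen carrier); sodium periodate [Na+].[O-]I(=O)(=O)=O
Why: Lemieux–Johnson cleavage; the monosubstituted vinyl group is dihydroxylated much faster than the electron-poor trisubstituted enal, and periodate cleaves the diol to the C4 aldehyde.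

Step 14
Reactants: 23 keto-enal-aldehyde
Product: 25 tetracyclic α-ketol (C3 ketone; equatorial C4 hydroxyl; C11 ketone; C15 OPMB), via Michael adduct 24 (not isolated)
Conditions: LiOt-Bu (0.3 equiv), THF (0.01 M), −40 → 0 °C; then 2-(pentafluorophenyl)-6,7-dihydro-5H-pyrrolo[2,1-c][1,2,4]triazol-2-ium tetrafluoroborate (0.2 equiv), 23 °C, same flask
Reagents that add atoms: none
Why: Proposed new method: lithium tert-butoxide removes the only enolisable proton of the ketone (C6–H; the other α-carbon is the quaternary C10), and the lithium enolate, held by the all-cis cyclopropane just below the β-carbon of the endo (E)-enal, adds to it in a 5-exo-trig Michael reaction that makes the C1–C6 bond between two quaternary carbons and closes the nortricyclene; the freed C2H2–C3HO arm is then turned by the triazolylidene into a Breslow intermediate (the neopentyl C4 aldehyde is too hindered to be the donor), which adds 6-exo-trig to the non-enolisable C4 aldehyde in a crossed benzoin reaction that makes C3–C4 and closes ring A. The closest known reaction types are the amine/carbene Michael–benzoin cascades of 1,3-dicarbonyl compounds with enals and the azolium-catalysed cyclisation of 1,6-dialdehydes to 2-hydroxycyclohexanones; new here are the unactivated ketone donor and the quaternary–quaternary bond. C6 can bond only on the face that carries the C9 arm; C1 is set by a closed transition state in which lithium bridges the enolate oxygen and the formyl oxygen, so that C2 lies over C11 and CH2OPMB over C7; C4 equilibrates through the enediol to the equatorial carbinol. The step needs the Michael addition to precede carbene addition to the enal (hence the staged addition of the azolium salt, which the Michael-derived enolate deprotonates), and the six-ring acyloin closure to win over the reversible five-ring aldol of C2 onto C4, which the fixed 60° torsion about C1–C6 disfavours.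

Step 15
Reactants: 25 tetracyclic α-ketol
Product: 26 cis-diol ketone (axial C3 hydroxyl; equatorial C4 hydroxyl; C11 ketone)
Conditions: NaBH4 (1.0 equiv), MeOH–CH2Cl2 (1:1), −40 °C
Reagents that add atoms: none
Why: borohydride reduction of the ring-A ketone only; axial approach is blocked by the axial CH2OPMB on C1 and the axial methyl on C5, so equatorial attack should give the axial C3 carbinol, while the C11 ketone between two quaternary carbons is left.

Step 16
Reactants: 26 cis-diol ketone
Product: 27 C11 carbinol α-ketol (C3 ketone; C4 hydroxyl; C11 hydroxyl anti to ring A)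
Conditions: t-BuOK (0.3 equiv), toluene–t-BuOH (4:1), 60 °C
Reagents that add atoms: none
Why: base-mediated intramolecular Meerwein–Ponndorf–Verley–Oppenauer redox (transannular 1,5-hydride shift): in the boat form of ring A the C3–H is a flagpole hydrogen facing the C11 carbonyl from the ring-A side, the face closed to external hydride, so the C11 oxygen should end on the C7 side as in the target, driven by loss of the two 1,3-diaxial contacts of the C3 hydroxyl.

Step 17
Reactants: 27 C11 carbinol α-ketol
Product: 28 triol ketone (C4, C11 and C15 hydroxyls; C3 ketone)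
Conditions: DDQ (1.5 equiv), CH2Cl2–pH 7 buffer (10:1), 0 → 23 °C
Reagents that add atoms: none
Why: oxidative cleavage of the p-methoxybenzyl ether under neutral conditions that spare the cyclopropylcarbinol and the α-ketol.

Step 18
Reactants: 28 triol ketone
Product: 29 triacetate ketone
Conditions: Ac2O (8 equiv), DMAP (1 equiv), pyridine, 40 °C
Reagents that add atoms: acetic anhydride CC(=O)OC(C)=O
Why: DMAP-catalysed acetylation of the C15, C4 and hindered C11 hydroxyls while C3 is still a ketone, which keeps the future free hydroxyl apart.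

Step 19
Reactants: 29 triacetate ketone
Product: 30 target CNP0111873.1
Conditions: NaBH4 (1.5 equiv), CeCl3·7H2O (1.5 equiv), MeOH, −78 °C; AcOH quench
Reagents that add atoms: none
Why: Luche-type borohydride reduction; equatorial attack (axial face blocked as in step 15) should give the axial C3 alcohol cis to the C4 acetate, and the cold buffered quench should suppress acetyl migration.

**Compound list**

1 | 2-methylcyclopent-2-en-1-one | CC1=CCCC1=O | starting material
2 | (R)-2-methylcyclopent-2-en-1-ol | O[C@@H]1CCC=C1C | intermediate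
3 | (R)-2-methylcyclopent-2-en-1-yl bromoacetate | BrCC(=O)O[C@@H]1CCC=C1C | intermediate
4 | (R)-2-methylcyclopent-2-en-1-yl diazoacetate | [N-]=[N+]=CC(=O)O[C@@H]1CCC=C1C | intermediate
5 | tricyclic cyclopropane lactone (all-cis cyclopropane; C11–O–C1(=O)–C9 bridge) | O=C1O[C@@H]2CC[C@@H]3[C@H]1[C@]23C | intermediate
6 | lactol of 5 (anomers) | OC1O[C@@H]2CC[C@@H]3[C@H]1[C@]23C | intermediate
7 | 6-endo-ethynyl-1-methylbicyclo[3.1.0]hexan-2-ol (OH cis to the cyclopropane) | C#C[C@H]1[C@H]2CC[C@@H](O)[C@@]12C | intermediate
8 | 6-endo-ethynyl-1-methylbicyclo[3.1.0]hexan-2-one | C#C[C@H]1[C@H]2CCC(=O)[C@@]12C | intermediate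
9 | 3-methylbut-2-en-1-ol (prenol) | CC(C)=CCO | starting material
10 | dimethyl ketal of 8 | C#C[C@H]1[C@H]2CCC(OC)(OC)[C@@]12C | intermediate
11 | prenyl enol ether of 8 | C#C[C@H]1[C@H]2CC=C(OCC=C(C)C)[C@@]12C | intermediate
12 | 6-endo-ethynyl-1-methyl-3-(2-methylbut-3-en-2-yl)bicyclo[3.1.0]hexan-2-one | C#C[C@H]1[C@H]2C[C@H](C(C)(C)C=C)C(=O)[C@@]12C | intermediate
13 | methyl 3-[bicyclic ketone of 12]prop-2-ynoate | COC(=O)C#C[C@H]1[C@H]2C[C@H](C(C)(C)C=C)C(=O)[C@@]12C | intermediate
14 | 4-methoxybenzyl alcohol | COc1ccc(CO)cc1 | starting material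
15 | tributyl(iodomethyl)stannane | CCCC[Sn](CCCC)(CCCC)CI | starting material
16 | tributyl[(4-methoxybenzyloxy)methyl]stannane | CCCC[Sn](CCCC)(CCCC)COCc1ccc(OC)cc1 | intermediate
17 | [(4-methoxybenzyloxy)methyl]lithium | [Li]COCc1ccc(OC)cc1 | intermediate
18 | lithium bis[(4-methoxybenzyloxy)methyl]cuprate | [Li+].COc1ccc(COC[Cu-]COCc2ccc(OC)cc2)cc1 | intermediate
19 | methyl (E)-4-(4-methoxybenzyloxy)-3-[bicyclic ketone]but-2-enoate | COC(=O)/C=C(/COCc1ccc(OC)cc1)[C@H]1[C@H]2C[C@H](C(C)(C)C=C)C(=O)[C@@]12C | intermediate
20 | (E)-allylic alcohol with C11 carbinol (C11 epimers) | OC/C=C(/COCc1ccc(OC)cc1)[C@H]1[C@H]2C[C@H](C(C)(C)C=C)C(O)[C@@]12C | intermediate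
21 | (E)-keto-enal with vinyl on C5 | O=C/C=C(/COCc1ccc(OC)cc1)[C@H]1[C@H]2C[C@H](C(C)(C)C=C)C(=O)[C@@]12C | intermediate
22 | vicinal diol from the vinyl group of 21 | O=C/C=C(/COCc1ccc(OC)cc1)[C@H]1[C@H]2C[C@H](C(C)(C)C(O)CO)C(=O)[C@@]12C | intermediate
23 | keto-enal-aldehyde | O=C/C=C(/COCc1ccc(OC)cc1)[C@H]1[C@H]2C[C@H](C(C)(C)C=O)C(=O)[C@@]12C | intermediate
24 | Michael adduct (nortricyclanone with CH2CHO on C1 and CMe2CHO on C6) | O=CC[C@@]1(COCc4ccc(OC)cc4)[C@]2(C(C)(C)C=O)C[C@@H]3[C@H]1[C@]3(C)C2=O | intermediate
25 | tetracyclic α-ketol (C3 ketone; C4 OH; C11 ketone; C15 OPMB) | COc1ccc(cc1)COC[C@]12CC(=O)[C@H](O)C(C)(C)[C@]13C[C@@H]1[C@H]2[C@]1(C)C3=O | intermediate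
26 | C3,C4-cis-diol with C11 ketone | COc1ccc(cc1)COC[C@]12C[C@H](O)[C@H](O)C(C)(C)[C@]13C[C@@H]1[C@H]2[C@]1(C)C3=O | intermediate
27 | C3 ketone with C4 and C11 hydroxyls | COc1ccc(cc1)COC[C@]12CC(=O)[C@H](O)C(C)(C)[C@]13C[C@@H]1[C@H]2[C@]1(C)[C@H]3O | intermediate
28 | triol ketone | OC[C@]12CC(=O)[C@H](O)C(C)(C)[C@]13C[C@@H]1[C@H]2[C@]1(C)[C@H]3O | intermediate
29 | triacetate ketone | CC(=O)OC[C@]12CC(=O)[C@H](OC(C)=O)C(C)(C)[C@]13C[C@@H]1[C@H]2[C@]1(C)[C@H]3OC(C)=O | intermediate
30 | CNP0111873.1 | CC(=O)OC[C@]12C[C@H](O)[C@H](OC(C)=O)C(C)(C)[C@]13C[C@@H]1[C@H]2[C@]1(C)[C@H]3OC(C)=O | target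

**Step count**

Total: 19 steps. Longest linear sequence: 18 steps (steps 1–8 and 10–19; step 9 is the side branch).

**Steps most likely to fail**

1. Step 14 (Proposed new method). The enal may be intercepted before the conjugate addition (carbene addition, γ-deprotonation with loss of alkene geometry), the C2 enolate may close onto the C4 aldehyde by aldol reaction before the acyloin forms, or facial selectivity at C1 may erode if the lithium bridge is lost.

2. Step 16. The hydride may not transfer if the boat form of ring A is too costly, or the base may scramble the α-ketol through the enediol. The fallback uses an external, equilibrating hydride donor and a different differentiation of the hydroxyls. It sets out from 26. 2,2-Dimethoxypropane and PPTS give the acetonide ketone F1. Equilibrating Meerwein–Ponndorf–Verley reduction (Al(Oi-Pr)3, i-PrOH, trace acetone, toluene, 100 °C) should give the more stable C11 carbinol acetonide F2. Ac2O and DMAP give the C11 acetate F3, DDQ gives the C15 alcohol F4, and aqueous AcOH removes the acetonide to give the triol monoacetate F5. Selective acetylation of the primary C15 and equatorial C4 hydroxyls (Ac2O 2.2 equiv, pyridine, 0 °C), the axial C3 hydroxyl between two 1,3-diaxial carbons being the slowest, reaches 30.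

3. Step 7. Ketal exchange at the hindered cyclopropyl ketone may be sluggish, or the enol ether may decompose thermally before the [3,3]-shift. The fallback builds the quaternary carbon by conjugate addition instead. It sets out from 8. TMSOTf and Et3N give the silyl enol ether F6. Mukaiyama aldol reaction with acetone (TiCl4, CH2Cl2, −78 °C) gives the β-hydroxy ketone F7. MsCl and Et3N, then DBU, give the isopropylidene ketone F8. 1,4-Addition of (CH2=CH)2CuLi with TMSCl in THF at −78 °C (one extra equivalent for the alkyne C–H) returns to 12.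

**Further compounds**

F1 | step 16 | acetonide ketone | COc1ccc(cc1)COC[C@]12C[C@@H]3OC(C)(C)O[C@@H]3C(C)(C)[C@]14C[C@@H]5[C@H]2[C@]5(C)C4=O
F2 | step 16 | C11 carbinol acetonide | COc1ccc(cc1)COC[C@]12C[C@@H]3OC(C)(C)O[C@@H]3C(C)(C)[C@]14C[C@@H]5[C@H]2[C@]5(C)[C@H]4O
F3 | step 16 | C11 acetate acetonide | COc1ccc(cc1)COC[C@]12C[C@@H]3OC(C)(C)O[C@@H]3C(C)(C)[C@]14C[C@@H]5[C@H]2[C@]5(C)[C@H]4OC(C)=O
F4 | step 16 | C15 alcohol acetonide | OC[C@]12C[C@@H]3OC(C)(C)O[C@@H]3C(C)(C)[C@]14C[C@@H]5[C@H]2[C@]5(C)[C@H]4OC(C)=O
F5 | step 16 | triol monoacetate | OC[C@]12C[C@H](O)[C@H](O)C(C)(C)[C@]13C[C@@H]1[C@H]2[C@]1(C)[C@H]3OC(C)=O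
F6 | step 7 | trimethylsilyl enol ether of 8 | C#C[C@H]1[C@H]2CC=C(O[Si](C)(C)C)[C@@]12C
F7 | step 7 | β-hydroxy ketone (acetone aldol) | C#C[C@H]1[C@H]2C[C@H](C(C)(C)O)C(=O)[C@@]12C
F8 | step 7 | isopropylidene ketone | C#C[C@H]1[C@H]2CC(=C(C)C)C(=O)[C@@]12C
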